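**Plan**
1. Retrosynthesis: after oxidation-level changes (C2 ketone from a silyl-protected carbinol, C4 CH2OH from a methyl ester) the cyclohexene is opened at C4–C5 and the heptenyl group is taken off C3 in the same operation. The acyclic ynoate epoxy aldehyde is then cut at C2–C3 (acetylide plus aldehyde), at the epoxide C–O bonds (allylic alcohol) and at the two C–C bonds of the C1 side chain.
2. Enabling feature: ring atoms C5(OH)–C4(=C3)–CH2OH are a reduced α-(hydroxyalkyl)acrylate. With the CH2OH carbon as an ester, C4 is the α-carbon of an allenoate formed when the heptenyl group adds to C3 of a 2-ynoate, and the cis-epoxide C6–C1 holds the C5 aldehyde within reach of C4.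
3. Forward order: but-2-yne-1,4-diol supplies C2–C1–C6–C5 (syn-hydrostannation fixes the Z-olefin, hence the cis-epoxide). Allyl, methacrylate and propiolate units are joined in turn, and the carbocycle, the only ring made by C–C bond formation, arises last (step 10).
4. Stereochemistry: C1 and C6 from the Sharpless epoxidation (reagent control); C5 from the ring closure (substrate control through a zinc chelate to the epoxide oxygen); olefin geometries from cross-metathesis and hydrozirconation; the C2 carbinol centre is temporary.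
5. Endgame: selective ester reduction, acetonide, oxidation at C2, acid deprotection.

Key step: step 10

Locants C1–C6 in the text are those of the target ring: C1 quaternary epoxide carbon, C2 carbonyl, C3 heptenyl carbon, C4 hydroxymethyl carbon, C5 carbinol, C6 epoxide CH.
Assumption: the configuration of the silyloxy carbon made in step 7 is erased in step 13; the epimer drawn is the one expected from non-chelated addition, and its epimer would be carried through in the same way.

**Route**

Step 1
Reactants: 1 but-2-yne-1,4-diol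
Product: 2 (E)-2-(tributylstannyl)but-2-ene-1,4-diol
Conditions: Bu3SnH, PdCl2(PPh3)2 (cat.), THF, 0 °C → rt
Reagents that add atoms: tributyltin hydride, CCCC[SnH](CCCC)CCCC
Why: Palladium-catalysed hydrostannation of an alkyne is a syn addition, so the two hydroxymethyl groups of the symmetrical diol end up cis on the new olefin and no regiochemical issue arises.

Step 2
Reactants: 2 (E)-2-(tributylstannyl)but-2-ene-1,4-diol
Product: 3 (E)-2-(tributylstannyl)-4-(triethylsilyloxy)but-2-en-1-ol
Conditions: Et3SiCl (1 equiv), imidazole, CH2Cl2, −78 °C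
Reagents that add atoms: chlorotriethylsilane, CC[Si](Cl)(CC)CC
Why: Silyl ether formation should occur at the hydroxyl remote from the bulky tributylstannyl group, which shields its neighbouring CH2OH and leaves that hydroxyl free to direct the later epoxidation.

Step 3
Reactants: 3 (E)-2-(tributylstannyl)-4-(triethylsilyloxy)but-2-en-1-ol; 4 allyl bromide
Product: 5 (Z)-2-[2-(triethylsilyloxy)ethylidene]pent-4-en-1-ol
Conditions: Pd2(dba)3 (cat.), AsPh3, NMP, 50 °C
Reagents that add atoms: none
Why: Stille coupling of the alkenylstannane with an allylic bromide proceeds with retention of olefin geometry and tolerates the free alcohol and the silyl ether.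

Step 4
Reactants: 5 (Z)-2-[2-(triethylsilyloxy)ethylidene]pent-4-en-1-ol; 6 tert-butyl methacrylate (excess)
Product: 7 tert-butyl (2E,5Z)-5-(hydroxymethyl)-2-methyl-7-(triethylsilyloxy)hepta-2,5-dienoate
Conditions: second-generation Hoveyda–Grubbs catalyst (cat.), CH2Cl2, 40 °C
Reagents that add atoms: none
Why: Olefin cross-metathesis of a terminal olefin with a methacrylate ester gives the trisubstituted E-enoate under thermodynamic control, while the trisubstituted allylic olefin is too hindered to engage the ruthenium carbene.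

Step 5
Reactants: 7 tert-butyl (2E,5Z)-5-(hydroxymethyl)-2-methyl-7-(triethylsilyloxy)hepta-2,5-dienoate
Product: 8 tert-butyl (E)-4-[(2S,3R)-2-(hydroxymethyl)-3-(triethylsilyloxymethyl)oxiran-2-yl]-2-methylbut-2-enoate
Conditions: Ti(OiPr)4, L-(+)-diethyl tartrate, t-BuOOH, 4 Å molecular sieves, CH2Cl2, −20 °C
Reagents that add atoms: tert-butyl hydroperoxide, CC(C)(C)OO
Why: Sharpless asymmetric epoxidation is directed by the free allylic hydroxyl to the adjacent olefin only (the enoate is inert), the L-(+)-tartrate selects the face that gives the (2S,3R)-epoxide, and the Z-olefin is transferred stereospecifically into the cis-epoxide that sets C1 and C6.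

Step 6
Reactants: 8 tert-butyl (E)-4-[(2S,3R)-2-(hydroxymethyl)-3-(triethylsilyloxymethyl)oxiran-2-yl]-2-methylbut-2-enoate
Product: 9 tert-butyl (E)-4-[(2R,3R)-2-formyl-3-(triethylsilyloxymethyl)oxiran-2-yl]-2-methylbut-2-enoate
Conditions: Dess–Martin periodinane, NaHCO3, CH2Cl2, 0 °C → rt
Reagents that add atoms: none
Why: Dess–Martin oxidation of the primary alcohol gives an aldehyde that cannot epimerise because its α-carbon is quaternary.

Step 7
Reactants: 9 tert-butyl (E)-4-[(2R,3R)-2-formyl-3-(triethylsilyloxymethyl)oxiran-2-yl]-2-methylbut-2-enoate; 10 methyl propiolate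
Product: 13 methyl (4S)-4-[(2R,3R)-2-[(E)-4-tert-butoxy-3-methyl-4-oxobut-2-enyl]-3-(triethylsilyloxymethyl)oxiran-2-yl]-4-(triethylsilyloxy)but-2-ynoate, via lithium acetylide 11 (not isolated), via lithium alkoxide 12 (not isolated)
Conditions: 10, LiN(SiMe3)2, THF, −78 °C; add 9; then Et3SiOTf, −78 → −40 °C
Reagents that add atoms: triethylsilyl triflate, CC[Si](CC)(CC)OS(=O)(=O)C(F)(F)F
Why: 1,2-Addition of a lithium acetylide to the aldehyde at −78 °C is followed by O-silylation of the alkoxide in the same flask; the new carbinol centre forms under Felkin–Anh-type substrate control and is only temporary.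

Step 8
Reactants: 13 methyl (4S)-4-[(2R,3R)-2-[(E)-4-tert-butoxy-3-methyl-4-oxobut-2-enyl]-3-(triethylsilyloxymethyl)oxiran-2-yl]-4-(triethylsilyloxy)but-2-ynoate
Product: 14 methyl (4S)-4-[(2R,3S)-2-[(E)-4-tert-butoxy-3-methyl-4-oxobut-2-enyl]-3-formyloxiran-2-yl]-4-(triethylsilyloxy)but-2-ynoate
Conditions: (COCl)2, DMSO, CH2Cl2, −78 → −40 °C; then Et3N, −78 → 0 °C
Reagents that add atoms: none
Why: Swern oxidation converts a primary triethylsilyl ether directly into the aldehyde (silyl transfer to the chlorosulfonium salt, then ylide fragmentation), whereas the secondary, neopentyl-type silyl ether is too hindered to react.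

Step 9
Reactants: 15 hept-1-yne
Product: 17 (E)-1-iodohept-1-ene, via alkenylzirconocene chloride 16 (not isolated)
Conditions: Cp2Zr(H)Cl, CH2Cl2, rt; then I2, 0 °C
Reagents that add atoms: iodine, II
Why: Hydrozirconation of the terminal alkyne is a syn, anti-Markovnikov addition, and iodinolysis of the carbon–zirconium bond with retention gives the E-alkenyl iodide.

Step 10
Reactants: 14 methyl (4S)-4-[(2R,3S)-2-[(E)-4-tert-butoxy-3-methyl-4-oxobut-2-enyl]-3-formyloxiran-2-yl]-4-(triethylsilyloxy)but-2-ynoate; 17 (E)-1-iodohept-1-ene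
Product: 21 tert-butyl (E)-4-[(1R,2S,5R,6R)-3-[(E)-hept-1-enyl]-5-hydroxy-4-(methoxycarbonyl)-2-(triethylsilyloxy)-7-oxabicyclo[4.1.0]hept-3-en-1-yl]-2-methylbut-2-enoate, via (E)-hept-1-enyllithium 18 (not isolated), via lithium diheptenylcuprate 19 (not isolated), via acyclic lithium allenoate 20 (not isolated)
Conditions: 17, t-BuLi, Et2O, −78 °C; CuBr·SMe2, −78 → −40 °C; cuprate (1 equiv) added to 14 in THF, −78 °C; then ZnCl2, −78 → −30 °C; aq. NH4Cl
Reagents that add atoms: none
Why: The Gilman reagent transfers its heptenyl group to C3, the β-carbon of the ynoate, much faster than it attacks the aldehyde at −78 °C, and the resulting allenoate, once transmetallated to zinc, is nucleophilic at C4 through the enolate lobe that lies in the plane of the C3 substituents, so attack on the tethered aldehyde carbon C5 from the side of the C2 arm forms the C4–C5 bond and can only give the endocyclic olefin with C2 and C5 cis. The closest known reaction types are the three-component cuprate/alkynoate/aldehyde conjugate addition–aldol coupling and the conjugate addition–cycloalkylation or –cycloacylation of 2-alkynoates that carry a tethered electrophile, which likewise give ring tetrasubstituted enoates. The six-membered carbocycle is closed in the 6-(enolexo)-exo-trig mode. The single new stereocentre, C5, is controlled by the substrate: zinc bridges the enolate oxygen, the aldehyde oxygen and the epoxide oxygen on the face opposite the C1 side chain (Zimmerman–Traxler-type closed transition state), which places the new hydroxyl cis to the epoxide oxygen, whereas the other face would bring the metal-bound oxygen 1,3-syn to the C1 methylene group. The step needs chemoselectivity for the ynoate over the aldehyde, the epoxide and the tert-butyl enoate, regioselectivity for C3, and facial selectivity at C5; these should be secured by the high acceptor reactivity of the ynoate (with inverse addition of one equivalent of cuprate), by the polarisation that the ester imposes on C4, and by the cis-epoxide, which both holds C5 next to C4 and supplies the chelating oxygen.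

Step 11
Reactants: 21 tert-butyl (E)-4-[(1R,2S,5R,6R)-3-[(E)-hept-1-enyl]-5-hydroxy-4-(methoxycarbonyl)-2-(triethylsilyloxy)-7-oxabicyclo[4.1.0]hept-3-en-1-yl]-2-methylbut-2-enoate
Product: 22 tert-butyl (E)-4-[(1R,2S,5R,6R)-3-[(E)-hept-1-enyl]-5-hydroxy-4-(hydroxymethyl)-2-(triethylsilyloxy)-7-oxabicyclo[4.1.0]hept-3-en-1-yl]-2-methylbut-2-enoate
Conditions: i-Bu2AlH, CH2Cl2, −78 °C; aq. KNaC4H4O6
Reagents that add atoms: none
Why: Hydride reduction of the methyl ester to the primary alcohol should be favoured over the tert-butyl enoate, because the C5 aluminium alkoxide can deliver hydride intramolecularly and tert-butyl esters react only slowly with i-Bu2AlH at −78 °C.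

Step 12
Reactants: 22 tert-butyl (E)-4-[(1R,2S,5R,6R)-3-[(E)-hept-1-enyl]-5-hydroxy-4-(hydroxymethyl)-2-(triethylsilyloxy)-7-oxabicyclo[4.1.0]hept-3-en-1-yl]-2-methylbut-2-enoate
Product: 24 5-O:4-CH2O-isopropylidene acetal of triol 23 (C2 hydroxyl free), via triol 23 (not isolated)
Conditions: PPTS, MeOH, 0 °C → rt; then Me2C(OMe)2, PPTS, acetone, rt
Reagents that add atoms: 2,2-dimethoxypropane, COC(C)(C)OC
Why: Acid-catalysed methanolysis removes the secondary silyl ether, and transketalisation then closes the only possible cyclic acetal, the six-membered one across the C5 hydroxyl and the C4 CH2OH (the C2 hydroxyl is trans to the CH2OH across the ring olefin and has no partner).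

Step 13
Reactants: 24 5-O:4-CH2O-isopropylidene acetal of triol 23 (C2 hydroxyl free)
Product: 25 5-O:4-CH2O-isopropylidene acetal of ambuic acid tert-butyl ester (C2 ketone)
Conditions: Dess–Martin periodinane, NaHCO3, CH2Cl2, 0 °C → rt
Reagents that add atoms: none
Why: Dess–Martin oxidation of the remaining secondary allylic alcohol gives the cross-conjugated dienone under buffered, non-epimerising conditions.

Step 14
Reactants: 25 5-O:4-CH2O-isopropylidene acetal of ambuic acid tert-butyl ester (C2 ketone)
Product: 26 (E)-4-[(1R,5R,6R)-3-[(E)-hept-1-enyl]-5-hydroxy-4-(hydroxymethyl)-2-oxo-7-oxabicyclo[4.1.0]hept-3-en-1-yl]-2-methylbut-2-enoic acid (ambuic acid)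
Conditions: CF3CO2H, CH2Cl2, H2O, 0 °C → rt
Reagents that add atoms: none
Why: Acidolysis hydrolyses the isopropylidene acetal and cleaves the tert-butyl ester with loss of 2-methylpropene, and the epoxide, now α to the ketone, is deactivated toward acid-promoted opening.

**Compound list**

1 | but-2-yne-1,4-diol | OCC#CCO | starting material
2 | (E)-2-(tributylstannyl)but-2-ene-1,4-diol | OC/C=C(/[Sn](CCCC)(CCCC)CCCC)CO | intermediate
3 | (E)-2-(tributylstannyl)-4-(triethylsilyloxy)but-2-en-1-ol | CC[Si](CC)(CC)OC/C=C(/[Sn](CCCC)(CCCC)CCCC)CO | intermediate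
4 | allyl bromide | C=CCBr | starting material
5 | (Z)-2-[2-(triethylsilyloxy)ethylidene]pent-4-en-1-ol | CC[Si](CC)(CC)OC/C=C(/CC=C)CO | intermediate
6 | tert-butyl methacrylate | C=C(C)C(=O)OC(C)(C)C | starting material
7 | tert-butyl (2E,5Z)-5-(hydroxymethyl)-2-methyl-7-(triethylsilyloxy)hepta-2,5-dienoate | CC[Si](CC)(CC)OC/C=C(/C/C=C(\C)C(=O)OC(C)(C)C)CO | intermediate
8 | tert-butyl (E)-4-[(2S,3R)-2-(hydroxymethyl)-3-(triethylsilyloxymethyl)oxiran-2-yl]-2-methylbut-2-enoate | CC[Si](CC)(CC)OC[C@H]1O[C@@]1(C/C=C(\C)C(=O)OC(C)(C)C)CO | intermediate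
9 | tert-butyl (E)-4-[(2R,3R)-2-formyl-3-(triethylsilyloxymethyl)oxiran-2-yl]-2-methylbut-2-enoate | CC[Si](CC)(CC)OC[C@H]1O[C@@]1(C/C=C(\C)C(=O)OC(C)(C)C)C=O | intermediate
10 | methyl propiolate | C#CC(=O)OC | starting material
11 | lithium acetylide of methyl propiolate | [Li]C#CC(=O)OC | intermediate (not isolated)
12 | lithium alkoxide from addition of 11 to 9 (alkoxide of the C4 carbinol of the but-2-ynoate) | CC[Si](CC)(CC)OC[C@H]1O[C@@]1(C/C=C(\C)C(=O)OC(C)(C)C)[C@@H]([O-])C#CC(=O)OC.[Li+] | intermediate (not isolated)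
13 | methyl (4S)-4-[(2R,3R)-2-[(E)-4-tert-butoxy-3-methyl-4-oxobut-2-enyl]-3-(triethylsilyloxymethyl)oxiran-2-yl]-4-(triethylsilyloxy)but-2-ynoate | CC[Si](CC)(CC)OC[C@H]1O[C@@]1(C/C=C(\C)C(=O)OC(C)(C)C)[C@@H](O[Si](CC)(CC)CC)C#CC(=O)OC | intermediate
14 | methyl (4S)-4-[(2R,3S)-2-[(E)-4-tert-butoxy-3-methyl-4-oxobut-2-enyl]-3-formyloxiran-2-yl]-4-(triethylsilyloxy)but-2-ynoate | O=C[C@H]1O[C@@]1(C/C=C(\C)C(=O)OC(C)(C)C)[C@@H](O[Si](CC)(CC)CC)C#CC(=O)OC | intermediate
15 | hept-1-yne | CCCCCC#C | starting material
16 | (E)-hept-1-enylzirconocene chloride | CCCCC/C=C/[Zr](Cl)(C1C=CC=C1)C1C=CC=C1 | intermediate (not isolated)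
17 | (E)-1-iodohept-1-ene | CCCCC/C=C/I | intermediate
18 | (E)-hept-1-enyllithium | CCCCC/C=C/[Li] | intermediate (not isolated)
19 | lithium di[(E)-hept-1-enyl]cuprate | [Li+].CCCCC/C=C/[Cu-]/C=C/CCCCC | intermediate (not isolated)
20 | acyclic lithium allenoate (conjugate adduct of 19 and 14, heptenyl on C3) | O=C[C@H]1O[C@@]1(C/C=C(\C)C(=O)OC(C)(C)C)[C@@H](O[Si](CC)(CC)CC)C(/C=C/CCCCC)=C=C([O-])OC.[Li+] | intermediate (not isolated)
21 | tert-butyl (E)-4-[(1R,2S,5R,6R)-3-[(E)-hept-1-enyl]-5-hydroxy-4-(methoxycarbonyl)-2-(triethylsilyloxy)-7-oxabicyclo[4.1.0]hept-3-en-1-yl]-2-methylbut-2-enoate | CCCCC/C=C/C1=C(C(=O)OC)[C@@H](O)[C@H]2O[C@@]2(C/C=C(\C)C(=O)OC(C)(C)C)[C@H]1O[Si](CC)(CC)CC | intermediate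
22 | tert-butyl (E)-4-[(1R,2S,5R,6R)-3-[(E)-hept-1-enyl]-5-hydroxy-4-(hydroxymethyl)-2-(triethylsilyloxy)-7-oxabicyclo[4.1.0]hept-3-en-1-yl]-2-methylbut-2-enoate | CCCCC/C=C/C1=C(CO)[C@@H](O)[C@H]2O[C@@]2(C/C=C(\C)C(=O)OC(C)(C)C)[C@H]1O[Si](CC)(CC)CC | intermediate
23 | tert-butyl (E)-4-[(1S,2S,5R,6R)-3-[(E)-hept-1-enyl]-2,5-dihydroxy-4-(hydroxymethyl)-7-oxabicyclo[4.1.0]hept-3-en-1-yl]-2-methylbut-2-enoate | CCCCC/C=C/C1=C(CO)[C@@H](O)[C@H]2O[C@@]2(C/C=C(\C)C(=O)OC(C)(C)C)[C@H]1O | intermediate (not isolated)
24 | 5-O:4-CH2O-isopropylidene acetal of triol 23 (C2 hydroxyl free, cis to the epoxide oxygen) | CCCCC/C=C/C1=C2COC(C)(C)O[C@H]2[C@H]3O[C@@]3(C/C=C(\C)C(=O)OC(C)(C)C)[C@H]1O | intermediate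
25 | 5-O:4-CH2O-isopropylidene acetal of ambuic acid tert-butyl ester (C2 ketone) | CCCCC/C=C/C1=C2COC(C)(C)O[C@H]2[C@H]3O[C@@]3(C/C=C(\C)C(=O)OC(C)(C)C)C1=O | intermediate
26 | (E)-4-[(1R,5R,6R)-3-[(E)-hept-1-enyl]-5-hydroxy-4-(hydroxymethyl)-2-oxo-7-oxabicyclo[4.1.0]hept-3-en-1-yl]-2-methylbut-2-enoic acid (ambuic acid) | CCCCC/C=C/C1=C(CO)[C@@H](O)[C@H]2O[C@@]2(C/C=C(\C)C(=O)O)C1=O | target

**Step count**

Total: 14 steps. Longest linear sequence: 13 steps (steps 1–8 and 10–14); step 9 is a one-step side branch.

**Steps most likely to fail**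

1. Step 10. What may go wrong: competing 1,2-addition of the cuprate to the epoxy aldehyde, protonation of the allenoate before ring closure, or attack on the wrong face of the aldehyde. The fallback sets out from 14 and returns at 21. The aldehyde is oxidised (NaClO2, NaH2PO4, 2-methylbut-2-ene, t-BuOH/H2O) to the glycidic acid F1, which is methylated (MeI, KHCO3, DMF) to the methyl glycidate F2. Conjugate addition of cuprate 19 to the ynoate of F2, now without a competing aldehyde, gives the allenoate F3 (not isolated). On warming, F3 acylates itself on the glycidate ester (conjugate addition–cycloacylation, a Dieckmann-type closure of the same C4–C5 bond) to give the 2-(methoxycarbonyl)cyclohex-2-enone F4. Luche reduction (NaBH4, CeCl3·7H2O, MeOH, −78 °C) should then deliver hydride anti to the epoxide oxygen and give 21.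

2. Step 11. What may go wrong: loss of chemoselectivity, that is, partial reduction of the tert-butyl enoate or incomplete reduction of the hindered ring ester. The fallback sets out from 21 and returns at 26. Both esters are reduced with excess i-Bu2AlH to the silyl ether triol F5. Methanolysis and ketalisation as in step 12 give, by way of the tetraol F6 (not isolated), the acetonide diol F7. Dess–Martin periodinane oxidises the C2 carbinol and the side-chain allylic alcohol together to the keto enal F8, Pinnick oxidation (NaClO2, NaH2PO4, 2-methylbut-2-ene) gives the acid F9, and aqueous acetic acid removes the acetonide to give 26. This path also avoids the strong-acid step.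

3. Step 14. What may go wrong: acid-promoted opening of the epoxide or ionisation of the allylic alcohols during the slow cleavage of the tert-butyl ester. The fallback sets out from 25 and returns at 26. The acetonide is removed first with aqueous acetic acid to give the tert-butyl ester F10. Me3SiOTf and 2,6-lutidine in CH2Cl2 then convert the tert-butyl ester into the silyl ester under buffered conditions, giving the tris-silyl derivative F11 (not isolated), and methanolic work-up releases 26.

**Further compounds**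

F1 | step 10 | (2S,3R)-3-[(E)-4-tert-butoxy-3-methyl-4-oxobut-2-enyl]-3-[(1S)-4-methoxy-4-oxo-1-(triethylsilyloxy)but-2-ynyl]oxirane-2-carboxylic acid (acid from 14) | OC(=O)[C@H]1O[C@@]1(C/C=C(\C)C(=O)OC(C)(C)C)[C@@H](O[Si](CC)(CC)CC)C#CC(=O)OC
F2 | step 10 | methyl ester of F1 | COC(=O)[C@H]1O[C@@]1(C/C=C(\C)C(=O)OC(C)(C)C)[C@@H](O[Si](CC)(CC)CC)C#CC(=O)OC
F3 | step 10 | lithium allenoate from 19 and F2 (not isolated) | COC(=O)[C@H]1O[C@@]1(C/C=C(\C)C(=O)OC(C)(C)C)[C@@H](O[Si](CC)(CC)CC)C(/C=C/CCCCC)=C=C([O-])OC.[Li+]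
F4 | step 10 | C5 ketone analogue of 21 (2-(methoxycarbonyl)cyclohex-2-enone) | CCCCC/C=C/C1=C(C(=O)OC)C(=O)[C@H]2O[C@@]2(C/C=C(\C)C(=O)OC(C)(C)C)[C@H]1O[Si](CC)(CC)CC
F5 | step 11 | analogue of 22 with the side chain reduced to (E)-4-hydroxy-3-methylbut-2-enyl | CCCCC/C=C/C1=C(CO)[C@@H](O)[C@H]2O[C@@]2(C/C=C(\C)CO)[C@H]1O[Si](CC)(CC)CC
F6 | step 11 | tetraol from F5 (not isolated) | CCCCC/C=C/C1=C(CO)[C@@H](O)[C@H]2O[C@@]2(C/C=C(\C)CO)[C@H]1O
F7 | step 11 | 5-O:4-CH2O-isopropylidene acetal of F6 | CCCCC/C=C/C1=C2COC(C)(C)O[C@H]2[C@H]3O[C@@]3(C/C=C(\C)CO)[C@H]1O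
F8 | step 11 | keto enal from F7 (C2 ketone, side-chain aldehyde) | CCCCC/C=C/C1=C2COC(C)(C)O[C@H]2[C@H]3O[C@@]3(C/C=C(\C)C=O)C1=O
F9 | step 11 | 5-O:4-CH2O-isopropylidene acetal of ambuic acid | CCCCC/C=C/C1=C2COC(C)(C)O[C@H]2[C@H]3O[C@@]3(C/C=C(\C)C(=O)O)C1=O
F10 | step 14 | ambuic acid tert-butyl ester | CCCCC/C=C/C1=C(CO)[C@@H](O)[C@H]2O[C@@]2(C/C=C(\C)C(=O)OC(C)(C)C)C1=O
F11 | step 14 | trimethylsilyl ester bis(trimethylsilyl) ether of ambuic acid (not isolated) | CCCCC/C=C/C1=C(CO[Si](C)(C)C)[C@@H](O[Si](C)(C)C)[C@H]2O[C@@]2(C/C=C(\C)C(=O)O[Si](C)(C)C)C1=O
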